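The route rests on cutting C2=C3 of the lower (terminal) epigallocatechin unit. In ring C of that unit C2 (bonded to O1 and ring B) and C3 (hydroxylated) are neighbouring oxygen-bearing carbons next to a C4 methylene, so each can be held as a carbonyl: a trioxybenzoate on O1 and an acetaldehyde on C4a. One low-valent titanium step joins the two carbonyl carbons, creates C2=C3 and closes ring C as a flav-2-ene, with the 4→8 bond already fixed. Its precursor is a benzylated, 3-O-silylated epigallocatechin whose C4 carries a phloroglucinol ring bearing the O-galloyl group between that C4 and a CH2CHO chain. Epoxidation and hydride opening then set C2 and C3; the upper unit arrives last.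

Key step: step 9

Assumption: flavan numbering and ring letters A, B, C are used within each unit, α is the face of ring B in a 2R unit (β the opposite face), acid 10 is bought, and the facial sense of the fructose-derived ketone in step 10 is assigned by analogy with 1-arylcycloalkenes.

Step 1
Reactants: 1 (−)-epigallocatechin
Product: 2 5,7,3',4',5'-penta-O-benzyl-(−)-epigallocatechin (2R,3R; 3-OH free)
Conditions: BnBr, K2CO3, DMF (degassed, N2), 0 °C → rt
Reagents that add atoms: benzyl bromide, BrCc1ccccc1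
Why: Williamson etherification in which carbonate deprotonates only the five phenols, so the secondary 3-OH stays free, while exclusion of oxygen protects the pyrogallol ring and the mild base leaves C2 and C3 untouched.

Step 2
Reactants: 2 5,7,3',4',5'-penta-O-benzyl-(−)-epigallocatechin
Product: 3 (2R,3R,4S)-4β-(2-ethoxyethoxy)-5,7,3',4',5'-penta-O-benzylepigallocatechin (3-OH free; alkoxy group trans to O-3)
Conditions: DDQ, 2-ethoxyethanol, CH2Cl2, rt
Reagents that add atoms: 2-ethoxyethanol, CCOCCO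
Why: DDQ benzylic oxidation, in which hydride abstraction at C4 gives a cation stabilised by the 5,7-dioxygenated ring A that the alcohol should trap from the β face, anti to the α groups at C2 and C3.

Step 3
Reactants: 3 4β-(2-ethoxyethoxy)-penta-O-benzylepigallocatechin
Product: 4 (2R,3R,4S)-3-O-(tert-butyldimethylsilyl)-4β-(2-ethoxyethoxy)-5,7,3',4',5'-penta-O-benzylepigallocatechin
Conditions: TBSCl, imidazole, DMF, 40 °C
Reagents that add atoms: tert-butyldimethylsilyl chloride, CC(C)(C)[Si](C)(C)Cl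
Why: Imidazole-promoted silylation of the only hydroxyl under non-acidic conditions that spare the C4 acetal-type ether, and a silyl ether rather than an ester is chosen so that O-3 of the middle unit stays inert to titanium and to hydride later.

Step 4
Reactants: 4 3-O-TBS-4β-(2-ethoxyethoxy)-penta-O-benzylepigallocatechin; 5 3,5-bis(benzyloxy)phenol
Product: 6 3-O-TBS-5,7,3',4',5'-penta-O-benzylepigallocatechin (2R,3R) bearing at C4β a 2-hydroxy-4,6-bis(benzyloxy)phenyl group (2,3-cis-3,4-trans)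
Conditions: 5 (3 equiv), Me3SiOTf (0.2 equiv), CH2Cl2, −78 → −40 °C; Et3N quench
Reagents that add atoms: none
Why: Friedel–Crafts alkylation by the C4 cation set free with Me3SiOTf, in which the phenol should react through the carbon ortho to its hydroxyl (flanked by OH and one benzyloxy group, also reachable by O-alkylation and O→C shift, whereas the para carbon lies between two benzyloxy groups) and from the β face, anti to the C2 aryl and C3 silyloxy groups, which sets C4.

Step 5
Reactants: 6 4β-[2-hydroxy-4,6-bis(benzyloxy)phenyl] compound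
Product: 7 3-O-TBS-penta-O-benzylepigallocatechin bearing at C4β a 2-allyloxy-4,6-bis(benzyloxy)phenyl group
Conditions: allyl bromide, K2CO3, DMF, rt
Reagents that add atoms: allyl bromide, C=CCBr
Why: Williamson O-allylation of the only acidic hydroxyl, with no other nucleophilic site in the molecule.

Step 6
Reactants: 7 aryl allyl ether
Product: 9 3-O-TBS-penta-O-benzylepigallocatechin bearing at C4β a 3-allyl-2-hydroxy-4,6-bis(benzyloxy)phenyl group, via cyclohexadienone 8 (not isolated)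
Conditions: PhNEt2, 185 °C, sealed tube, Ar
Reagents that add atoms: none
Why: Aromatic Claisen [3,3] shift from oxygen to the only unsubstituted ortho carbon (the future C4a), followed by enolisation of the dienone, the other ortho carbon being blocked by the flavanyl group and the amine solvent keeping the medium non-acidic.

Step 7
Reactants: 9 C-allyl phenol; 10 3,4,5-tris(benzyloxy)benzoic acid
Product: 11 3-O-TBS-penta-O-benzylepigallocatechin bearing at C4β a 3-allyl-4,6-bis(benzyloxy)-2-[3,4,5-tris(benzyloxy)benzoyloxy]phenyl group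
Conditions: DCC, DMAP (1 equiv), CH2Cl2, rt → 40 °C
Reagents that add atoms: none
Why: Steglich esterification through the N-acylpyridinium ion, which is reactive enough for the doubly ortho-substituted phenol, the only hydroxyl in 9.

Step 8
Reactants: 11 allyl aryl ester
Product: 13 3-O-TBS-penta-O-benzylepigallocatechin bearing at C4β a 4,6-bis(benzyloxy)-3-(2-oxoethyl)-2-[3,4,5-tris(benzyloxy)benzoyloxy]phenyl group, via diol 12 (not isolated)
Conditions: OsO4 (2 mol %), NaIO4, 2,6-lutidine, dioxane–H2O, rt; aldehyde used at once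
Reagents that add atoms: osmium tetroxide, O=[Os](=O)(=O)=O; sodium periodate (keeps OsO4 in turnover), [Na+].[O-]I(=O)(=O)=O
Why: Lemieux–Johnson cleavage, in which OsO4 dihydroxylates the terminal alkene (the only C=C) and periodate cleaves the diol as it forms, so that acyl transfer from the aryl ester to the diol has little time and the buffered medium spares the enolisable arylacetaldehyde.

Step 9
Reactants: 13 aldehyde ester
Product: 14 3-O-TBS-penta-O-benzylepigallocatechin bonded through C4β to C8 of 5,7-bis(benzyloxy)-2-[3,4,5-tris(benzyloxy)phenyl]-4H-chromene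
Conditions: TiCl3(DME)1.5, Zn–Cu couple, DME, reflux; 13 added by syringe pump over about 20 h; aqueous K2CO3 work-up
Reagents that add atoms: none
Why: Low-valent titanium reduces the aldehyde to a titanium-bound ketyl that adds to the carbonyl carbon of the neighbouring O1 trioxybenzoate, and the resulting titanium 1,2-diolate is deoxygenated on the oxophilic metal to the C2=C3 enol ether. The closest known reaction type is the titanium-mediated intramolecular oxo–ester (McMurry-type) coupling that turns acyloxy carbonyl compounds into benzofurans and cyclic enol ethers. Ring C of the terminal unit closes in a 6-exo-trig mode (the C3 ketyl carbon attacks the ester C=O, whose oxygen stays outside the ring), with O1, C8a, C4a and C4 already in place. No stereocentre is formed, and C2, C3 and C4 of the middle unit are remote from both carbonyls and are not at risk. The step needs cyclisation to outrun pinacol dimerisation and over-reduction, which the ortho placement of ester and CH2CHO on ring A, slow addition into excess reagent and the absence of any second acyl group should secure, while the zinc-based reductant spares the aryl benzyl ethers and the basic work-up spares the enol ether. Because O1 is flanked by C8 (already bonded to C4 of the middle unit) and C4a before the ring exists, only the 4→8 isomer can form.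

Step 10
Reactants: 14 flav-2-ene dimer
Product: 16 3-O-TBS-penta-O-benzylepigallocatechin-(4β→8)-5,7,3',4',5'-penta-O-benzylepigallocatechin with free 3-OH in the lower (2R,3R) unit, via epoxide 15 (not isolated)
Conditions: D-fructose-derived Shi ketone (0.3 equiv), KHSO5, K2CO3, Bu4NHSO4, CH2(OMe)2–MeCN–aq. Na2B4O7, −10 → 0 °C; cold extractive work-up; then LiBHEt3, THF, −78 → 0 °C
Reagents that add atoms: potassium peroxymonosulfate, [K+].[O-]S(=O)(=O)OO
Why: Shi epoxidation, in which the chiral dioxirane should add oxygen to the α face of the electron-rich trisubstituted C2=C3 through its spiro transition state (reagent control, setting C3), followed by SN2 hydride opening of the crude epoxy acetal at the benzylic C2 with inversion, which places H-2 on the β face and leaves ring B cis to O-3 (2R,3R).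

Step 11
Reactants: 16 dimer with free lower 3-OH
Product: 17 3-O-TBS-penta-O-benzylepigallocatechin-(4β→8)-3,5,7,3',4',5'-hexa-O-benzylepigallocatechin
Conditions: NaH, BnBr, Bu4NI (cat.), DMF, 0 °C → rt
Reagents that add atoms: benzyl bromide, BrCc1ccccc1
Why: Williamson benzylation of the only free hydroxyl, with no base-labile group present, the silyl ether untouched and the new benzyl group due to fall with the others in the last step.

Step 12
Reactants: 17 fully protected dimer
Product: 18 5,7,3',4',5'-penta-O-benzylepigallocatechin-(4β→8)-3,5,7,3',4',5'-hexa-O-benzylepigallocatechin (3-OH of the upper unit of this dimer free)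
Conditions: Bu4NF, THF, rt → 50 °C
Reagents that add atoms: none
Why: Fluoride-driven cleavage of the Si–O bond, selective because every other oxygen is a benzyl or ring ether.

Step 13
Reactants: 18 dimer alcohol; 10 3,4,5-tris(benzyloxy)benzoic acid
Product: 19 3-O-[3,4,5-tris(benzyloxy)benzoyl]-penta-O-benzylepigallocatechin-(4β→8)-hexa-O-benzylepigallocatechin
Conditions: DCC, DMAP, CH2Cl2, rt
Reagents that add atoms: none
Why: Steglich esterification of the single free hydroxyl, the hindered axial 3-OH next to C4, with retention at C3 since its C–O bond is not touched.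

Step 14
Reactants: 19 dimer gallate; 3 4β-(2-ethoxyethoxy)-penta-O-benzylepigallocatechin (from step 2)
Product: 20 nonadeca-O-benzyl ether of epigallocatechin-(4β→8)-epigallocatechin 3-O-gallate-(4β→8)-epigallocatechin (3-OH of the upper unit free, lower 3-OH benzylated)
Conditions: 19 (2 equiv), Me3SiOTf (0.5 equiv), CH2Cl2, −78 → −40 °C; Et3N quench
Reagents that add atoms: none
Why: Friedel–Crafts alkylation by the C4 cation of 3 at C8 of the gallate-bearing unit, the least hindered free ring A carbon (each C6 lies between two benzyloxy groups), from the β face trans to O-3, with excess nucleophile holding back self-condensation of 3.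

Step 15
Reactants: 20 protected trimer
Product: 21 epigallocatechin-(4β→8)-epigallocatechin 3-O-gallate-(4β→8)-epigallocatechin (target)
Conditions: H2 (1 atm), Pd(OH)2/C, THF–MeOH–H2O, rt
Reagents that add atoms: none
Why: Hydrogenolysis of all nineteen benzyl ethers under neutral conditions that should leave the gallate ester, the ring C ethers and both interflavan bonds intact.

Compound list

1 | (−)-epigallocatechin, (2R,3R)-2-(3,4,5-trihydroxyphenyl)chromane-3,5,7-triol | O[C@@H]1Cc2c(O)cc(O)cc2O[C@@H]1c1cc(O)c(O)c(O)c1 | starting material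

2 | 5,7,3',4',5'-penta-O-benzyl-(−)-epigallocatechin (2R,3R) | O[C@@H]1Cc2c(OCc9ccccc9)cc(OCc9ccccc9)cc2O[C@@H]1c7cc(OCc9ccccc9)c(OCc9ccccc9)c(OCc9ccccc9)c7 | intermediate

3 | (2R,3R,4S)-4β-(2-ethoxyethoxy)-5,7,3',4',5'-penta-O-benzylepigallocatechin, 3-OH free | O[C@@H]1[C@@H](OCCOCC)c2c(OCc9ccccc9)cc(OCc9ccccc9)cc2O[C@@H]1c7cc(OCc9ccccc9)c(OCc9ccccc9)c(OCc9ccccc9)c7 | intermediate

4 | (2R,3R,4S)-3-O-TBS-4β-(2-ethoxyethoxy)-5,7,3',4',5'-penta-O-benzylepigallocatechin | CC(C)(C)[Si](C)(C)O[C@@H]1[C@@H](OCCOCC)c2c(OCc9ccccc9)cc(OCc9ccccc9)cc2O[C@@H]1c7cc(OCc9ccccc9)c(OCc9ccccc9)c(OCc9ccccc9)c7 | intermediate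

5 | 3,5-bis(benzyloxy)phenol | Oc1cc(OCc2ccccc2)cc(OCc2ccccc2)c1 | starting material

6 | 3-O-TBS-penta-O-benzylepigallocatechin (2R,3R) with a 2-hydroxy-4,6-bis(benzyloxy)phenyl group at C4β | CC(C)(C)[Si](C)(C)O[C@@H]1[C@@H](c2c(OCc9ccccc9)cc(OCc9ccccc9)cc2O)c2c(OCc9ccccc9)cc(OCc9ccccc9)cc2O[C@@H]1c7cc(OCc9ccccc9)c(OCc9ccccc9)c(OCc9ccccc9)c7 | intermediate

7 | 3-O-TBS-penta-O-benzylepigallocatechin with a 2-allyloxy-4,6-bis(benzyloxy)phenyl group at C4β | CC(C)(C)[Si](C)(C)O[C@@H]1[C@@H](c2c(OCc9ccccc9)cc(OCc9ccccc9)cc2OCC=C)c2c(OCc9ccccc9)cc(OCc9ccccc9)cc2O[C@@H]1c7cc(OCc9ccccc9)c(OCc9ccccc9)c(OCc9ccccc9)c7 | intermediate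

8 | 6-allyl-3,5-bis(benzyloxy)cyclohexa-2,4-dien-1-one bonded through its C2 to C4β of 3-O-TBS-penta-O-benzylepigallocatechin (C6 epimers) | CC(C)(C)[Si](C)(C)O[C@@H]1[C@@H](C2=C(OCc9ccccc9)C=C(OCc9ccccc9)C(CC=C)C2=O)c2c(OCc9ccccc9)cc(OCc9ccccc9)cc2O[C@@H]1c7cc(OCc9ccccc9)c(OCc9ccccc9)c(OCc9ccccc9)c7 | intermediate

9 | 3-O-TBS-penta-O-benzylepigallocatechin with a 3-allyl-2-hydroxy-4,6-bis(benzyloxy)phenyl group at C4β | CC(C)(C)[Si](C)(C)O[C@@H]1[C@@H](c2c(OCc9ccccc9)cc(OCc9ccccc9)c(CC=C)c2O)c2c(OCc9ccccc9)cc(OCc9ccccc9)cc2O[C@@H]1c7cc(OCc9ccccc9)c(OCc9ccccc9)c(OCc9ccccc9)c7 | intermediate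

10 | 3,4,5-tris(benzyloxy)benzoic acid | OC(=O)c1cc(OCc2ccccc2)c(OCc2ccccc2)c(OCc2ccccc2)c1 | starting material

11 | 3-O-TBS-penta-O-benzylepigallocatechin with a 3-allyl-4,6-bis(benzyloxy)-2-[3,4,5-tris(benzyloxy)benzoyloxy]phenyl group at C4β | CC(C)(C)[Si](C)(C)O[C@@H]1[C@@H](c2c(OCc9ccccc9)cc(OCc9ccccc9)c(CC=C)c2OC(=O)c7cc(OCc9ccccc9)c(OCc9ccccc9)c(OCc9ccccc9)c7)c2c(OCc9ccccc9)cc(OCc9ccccc9)cc2O[C@@H]1c7cc(OCc9ccccc9)c(OCc9ccccc9)c(OCc9ccccc9)c7 | intermediate

12 | the 3-(2,3-dihydroxypropyl) analogue of 11 (carbinol epimers) | CC(C)(C)[Si](C)(C)O[C@@H]1[C@@H](c2c(OCc9ccccc9)cc(OCc9ccccc9)c(CC(O)CO)c2OC(=O)c7cc(OCc9ccccc9)c(OCc9ccccc9)c(OCc9ccccc9)c7)c2c(OCc9ccccc9)cc(OCc9ccccc9)cc2O[C@@H]1c7cc(OCc9ccccc9)c(OCc9ccccc9)c(OCc9ccccc9)c7 | intermediate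

13 | 3-O-TBS-penta-O-benzylepigallocatechin with a 4,6-bis(benzyloxy)-3-(2-oxoethyl)-2-[3,4,5-tris(benzyloxy)benzoyloxy]phenyl group at C4β | CC(C)(C)[Si](C)(C)O[C@@H]1[C@@H](c2c(OCc9ccccc9)cc(OCc9ccccc9)c(CC=O)c2OC(=O)c7cc(OCc9ccccc9)c(OCc9ccccc9)c(OCc9ccccc9)c7)c2c(OCc9ccccc9)cc(OCc9ccccc9)cc2O[C@@H]1c7cc(OCc9ccccc9)c(OCc9ccccc9)c(OCc9ccccc9)c7 | intermediate

14 | 3-O-TBS-penta-O-benzylepigallocatechin bonded through C4β to C8 of 5,7-bis(benzyloxy)-2-[3,4,5-tris(benzyloxy)phenyl]-4H-chromene | CC(C)(C)[Si](C)(C)O[C@@H]1[C@@H](c2c(OCc9ccccc9)cc(OCc9ccccc9)c3c2OC(c7cc(OCc9ccccc9)c(OCc9ccccc9)c(OCc9ccccc9)c7)=CC3)c2c(OCc9ccccc9)cc(OCc9ccccc9)cc2O[C@@H]1c7cc(OCc9ccccc9)c(OCc9ccccc9)c(OCc9ccccc9)c7 | intermediate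

15 | the 2α,3α-epoxide of 14 (oxirane oxygen on the face of the later 3-OH) | CC(C)(C)[Si](C)(C)O[C@@H]1[C@@H](c2c(OCc9ccccc9)cc(OCc9ccccc9)c3c2O[C@]4(c7cc(OCc9ccccc9)c(OCc9ccccc9)c(OCc9ccccc9)c7)O[C@@H]4C3)c2c(OCc9ccccc9)cc(OCc9ccccc9)cc2O[C@@H]1c7cc(OCc9ccccc9)c(OCc9ccccc9)c(OCc9ccccc9)c7 | intermediate

16 | 3-O-TBS-penta-O-benzylepigallocatechin-(4β→8)-5,7,3',4',5'-penta-O-benzylepigallocatechin, lower unit (2R,3R) with free 3-OH | CC(C)(C)[Si](C)(C)O[C@@H]1[C@@H](c2c(OCc9ccccc9)cc(OCc9ccccc9)c3c2O[C@H](c7cc(OCc9ccccc9)c(OCc9ccccc9)c(OCc9ccccc9)c7)[C@H](O)C3)c2c(OCc9ccccc9)cc(OCc9ccccc9)cc2O[C@@H]1c7cc(OCc9ccccc9)c(OCc9ccccc9)c(OCc9ccccc9)c7 | intermediate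

17 | 3-O-TBS-penta-O-benzylepigallocatechin-(4β→8)-3,5,7,3',4',5'-hexa-O-benzylepigallocatechin | CC(C)(C)[Si](C)(C)O[C@@H]1[C@@H](c2c(OCc9ccccc9)cc(OCc9ccccc9)c3c2O[C@H](c7cc(OCc9ccccc9)c(OCc9ccccc9)c(OCc9ccccc9)c7)[C@H](OCc9ccccc9)C3)c2c(OCc9ccccc9)cc(OCc9ccccc9)cc2O[C@@H]1c7cc(OCc9ccccc9)c(OCc9ccccc9)c(OCc9ccccc9)c7 | intermediate

18 | penta-O-benzylepigallocatechin-(4β→8)-hexa-O-benzylepigallocatechin, 3-OH of the 4-substituted unit free | O[C@@H]1[C@@H](c2c(OCc9ccccc9)cc(OCc9ccccc9)c3c2O[C@H](c7cc(OCc9ccccc9)c(OCc9ccccc9)c(OCc9ccccc9)c7)[C@H](OCc9ccccc9)C3)c2c(OCc9ccccc9)cc(OCc9ccccc9)cc2O[C@@H]1c7cc(OCc9ccccc9)c(OCc9ccccc9)c(OCc9ccccc9)c7 | intermediate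

19 | 3-O-[3,4,5-tris(benzyloxy)benzoyl]-penta-O-benzylepigallocatechin-(4β→8)-hexa-O-benzylepigallocatechin | O=C(O[C@@H]1[C@@H](c2c(OCc9ccccc9)cc(OCc9ccccc9)c3c2O[C@H](c7cc(OCc9ccccc9)c(OCc9ccccc9)c(OCc9ccccc9)c7)[C@H](OCc9ccccc9)C3)c2c(OCc9ccccc9)cc(OCc9ccccc9)cc2O[C@@H]1c7cc(OCc9ccccc9)c(OCc9ccccc9)c(OCc9ccccc9)c7)c7cc(OCc9ccccc9)c(OCc9ccccc9)c(OCc9ccccc9)c7 | intermediate

20 | nonadeca-O-benzyl ether of epigallocatechin-(4β→8)-epigallocatechin 3-O-gallate-(4β→8)-epigallocatechin (upper 3-OH free) | O=C(O[C@@H]1[C@@H](c2c(OCc9ccccc9)cc(OCc9ccccc9)c3c2O[C@H](c7cc(OCc9ccccc9)c(OCc9ccccc9)c(OCc9ccccc9)c7)[C@H](OCc9ccccc9)C3)c2c(OCc9ccccc9)cc(OCc9ccccc9)c([C@H]3c4c(OCc9ccccc9)cc(OCc9ccccc9)cc4O[C@H](c7cc(OCc9ccccc9)c(OCc9ccccc9)c(OCc9ccccc9)c7)[C@@H]3O)c2O[C@@H]1c7cc(OCc9ccccc9)c(OCc9ccccc9)c(OCc9ccccc9)c7)c7cc(OCc9ccccc9)c(OCc9ccccc9)c(OCc9ccccc9)c7 | intermediate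

21 | epigallocatechin-(4β→8)-epigallocatechin 3-O-gallate-(4β→8)-epigallocatechin (CNP0278699.1) | O=C(O[C@@H]1[C@@H](c2c(O)cc(O)c3c2O[C@H](c2cc(O)c(O)c(O)c2)[C@H](O)C3)c2c(O)cc(O)c([C@H]3c4c(O)cc(O)cc4O[C@H](c4cc(O)c(O)c(O)c4)[C@@H]3O)c2O[C@@H]1c1cc(O)c(O)c(O)c1)c1cc(O)c(O)c(O)c1 | target

Total step count: 15.
Longest linear sequence: 15 steps (1 → 21); compound 3 is drawn from the same line for step 14, and 5 and 10 are bought.

Steps most likely to fail

Step 9. The titanium ketyl may dimerise between molecules (pinacol coupling), be reduced on to the alcohol, or add to the ester and then expel the hindered phenoxide instead of being deoxygenated; the electron-rich, twisted trioxybenzoate is a reluctant acceptor. The fallback sets out from 11 and comes back at 14. Petasis methylenation of the aryl ester carbonyl with Cp2TiMe2 (toluene, 70 °C) should give the aryl 1-arylvinyl ether F1. Ring-closing metathesis of its enol ether with the neighbouring allyl group (second-generation Grubbs catalyst, toluene, 80 °C) then closes the same ring C and forms the same C2=C3 bond by loss of ethylene, giving 14.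

Step 10. The epoxy acetal may ionise at C2 in the aqueous medium or on concentration, the dioxirane may show poor facial selectivity on the crowded chromene, or hydride may arrive after ionisation on the face of O-3 and give the 2,3-trans unit. The fallback sets out from 14 and comes back at 16 without an epoxide. Hydroboration–oxidation (BH3·SMe2 or the matching antipode of monoisopinocampheylborane, then NaOH/H2O2) adds H to C2 and OH to C3 on one face and should give, after separation from its lower-unit diastereomer, the 2,3-trans (2R,3S) alcohol F2. Dess–Martin oxidation gives the flavan-3-one F3, and LiBH(s-Bu)3 at −78 °C should deliver hydride anti to ring B to give the 2,3-cis alcohol 16.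

Step 4. The C4 cation may attack the carbon para to the free hydroxyl (between the two benzyloxy groups) or the phenol oxygen, instead of the ortho carbon. The fallback sets out from 4 and comes back at 7, and it uses a para preference instead of fighting it. Commercial 5-(benzyloxy)benzene-1,3-diol (Oc1cc(O)cc(OCc2ccccc2)c1) is mono-allylated (allyl bromide, 1 equiv, K2CO3, acetone) to 3-allyloxy-5-benzyloxyphenol F4. Me3SiOTf coupling of 4 with F4 at the carbon para to the hydroxyl should give the 4β-(2-allyloxy-6-benzyloxy-4-hydroxyphenyl) compound F5, and benzylation of its remaining phenol (BnBr, K2CO3, DMF) gives 7.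

Further compounds

F1 | step 9 | 3-O-TBS-penta-O-benzylepigallocatechin with a 3-allyl-4,6-bis(benzyloxy)-2-{1-[3,4,5-tris(benzyloxy)phenyl]vinyloxy}phenyl group at C4β | CC(C)(C)[Si](C)(C)O[C@@H]1[C@@H](c2c(OCc9ccccc9)cc(OCc9ccccc9)c(CC=C)c2OC(=C)c7cc(OCc9ccccc9)c(OCc9ccccc9)c(OCc9ccccc9)c7)c2c(OCc9ccccc9)cc(OCc9ccccc9)cc2O[C@@H]1c7cc(OCc9ccccc9)c(OCc9ccccc9)c(OCc9ccccc9)c7

F2 | step 10 | 3-O-TBS-penta-O-benzylepigallocatechin-(4β→8)-5,7,3',4',5'-penta-O-benzylgallocatechin, lower unit 2,3-trans (2R,3S) with free 3-OH | CC(C)(C)[Si](C)(C)O[C@@H]1[C@@H](c2c(OCc9ccccc9)cc(OCc9ccccc9)c3c2O[C@H](c7cc(OCc9ccccc9)c(OCc9ccccc9)c(OCc9ccccc9)c7)[C@@H](O)C3)c2c(OCc9ccccc9)cc(OCc9ccccc9)cc2O[C@@H]1c7cc(OCc9ccccc9)c(OCc9ccccc9)c(OCc9ccccc9)c7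

F3 | step 10 | 3-O-TBS-penta-O-benzylepigallocatechin bonded through C4β to C8 of (2R)-5,7-bis(benzyloxy)-2-[3,4,5-tris(benzyloxy)phenyl]chroman-3-one | CC(C)(C)[Si](C)(C)O[C@@H]1[C@@H](c2c(OCc9ccccc9)cc(OCc9ccccc9)c3c2O[C@H](c7cc(OCc9ccccc9)c(OCc9ccccc9)c(OCc9ccccc9)c7)C(=O)C3)c2c(OCc9ccccc9)cc(OCc9ccccc9)cc2O[C@@H]1c7cc(OCc9ccccc9)c(OCc9ccccc9)c(OCc9ccccc9)c7

F4 | step 4 | 3-allyloxy-5-benzyloxyphenol | Oc1cc(OCC=C)cc(OCc2ccccc2)c1

F5 | step 4 | 3-O-TBS-penta-O-benzylepigallocatechin with a 2-allyloxy-6-benzyloxy-4-hydroxyphenyl group at C4β | CC(C)(C)[Si](C)(C)O[C@@H]1[C@@H](c2c(OCc9ccccc9)cc(O)cc2OCC=C)c2c(OCc9ccccc9)cc(OCc9ccccc9)cc2O[C@@H]1c7cc(OCc9ccccc9)c(OCc9ccccc9)c(OCc9ccccc9)c7
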